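The flavone is cut at C3–C4 and O1–C2. C4 hangs on C4a, whose ring A neighbours C5 and C8a both carry oxygen, so the C4 synthon can be an aryl nitrile oxide shielded on both flanks against dimerisation; C3 needs an oxygen handle, carried as boron. One (3+2) cycloaddition to a ring B alkynyl pinacol boronate forms C4–C3, stores C4 as C=N and C2 as C–O in an isoxazole, and puts boron on the future C3. The dipole is a hexasubstituted benzonitrile oxide with OMOM (future O1) on one flank and a diphenylmethylene ketal across O5/O6 on the other; the partner is the 3,5-bis(benzyloxy)-4-methoxyphenyl alkynylboronate.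

Key step: step 13

Remark: positions are given in flavone numbering; the target has no stereocentre, the double-bond geometries of 8, 9, 23 and 24 are without consequence, and 25 is racemic and loses its stereocentre on dehydration.

Step 1
Reactants: 1 2,3-dimethoxy-1,4-benzoquinone
Product: 2 5,6-dimethoxybenzene-1,2,4-triyl triacetate
Conditions: Ac2O, cat. H2SO4, 25–40 °C
Reagents that add atoms: acetic anhydride CC(=O)OC(C)=O
Why: Thiele–Winter acetoxylation: the acid-activated quinone takes up acetate at its unsubstituted C5–C6 edge (both sites are equivalent by symmetry) and the adduct is trapped as the aromatic triacetate, which installs the fifth ring oxygen.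

Step 2
Reactants: 2 5,6-dimethoxybenzene-1,2,4-triyl triacetate
Product: 3 5,6-dimethoxybenzene-1,2,4-triol
Conditions: cat. conc. HCl, degassed MeOH, reflux, Ar; evaporated and used crude
Reagents that add atoms: none
Why: Acid-catalysed methanolysis (transesterification) of the three aryl acetates frees the phenols without base, under which this hydroxyhydroquinone would air-oxidise.

Step 3
Reactants: 3 5,6-dimethoxybenzene-1,2,4-triol, 4 dichlorodiphenylmethane
Product: 5 6,7-dimethoxy-2,2-diphenyl-1,3-benzodioxol-5-ol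
Conditions: Ph2O, 170 °C, Ar stream
Reagents that add atoms: none
Why: Ketalisation of a catechol with a gem-dichloride: only the two adjacent hydroxyls can close the five-membered dioxole, so the lone hydroxyl next to the free ring position should stay free.

Step 4
Reactants: 5 6,7-dimethoxy-2,2-diphenyl-1,3-benzodioxol-5-ol
Product: 6 5-hydroxy-6,7-dimethoxy-2,2-diphenyl-1,3-benzodioxole-4-carbaldehyde
Conditions: MgCl2, Et3N, (CH2O)n, MeCN, reflux
Reagents that add atoms: paraformaldehyde (as formaldehyde) C=O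
Why: Casnati–Skattebøl ortho-formylation: the magnesium phenoxide delivers formaldehyde to the only unsubstituted ring carbon, ortho to the phenol, and a second formaldehyde oxidises the resulting benzylic alkoxide by hydride transfer, all under basic conditions that spare the ketal.

Step 5
Reactants: 6 5-hydroxy-6,7-dimethoxy-2,2-diphenyl-1,3-benzodioxole-4-carbaldehyde
Product: 7 6,7-dimethoxy-5-(methoxymethoxy)-2,2-diphenyl-1,3-benzodioxole-4-carbaldehyde
Conditions: MOMCl, K2CO3, DMF, 0 °C → rt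
Reagents that add atoms: chloromethyl methyl ether COCCl
Why: Williamson-type O-alkylation of the phenoxide with the reactive α-chloro ether masks the future O1 as an acid-labile acetal, while the aldehyde, lacking α-hydrogens, is inert to carbonate.

Step 6
Reactants: 7 6,7-dimethoxy-5-(methoxymethoxy)-2,2-diphenyl-1,3-benzodioxole-4-carbaldehyde
Product: 8 (E)-6,7-dimethoxy-5-(methoxymethoxy)-2,2-diphenyl-1,3-benzodioxole-4-carbaldehyde oxime
Conditions: NH2OH·HCl, NaOAc, EtOH/H2O, rt → 50 °C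
Reagents that add atoms: hydroxylamine hydrochloride NO.Cl
Why: Oxime condensation under acetate buffer is mild enough for the MOM acetal and the ketal; the E isomer is expected, but the geometry is erased in the next step.

Step 7
Reactants: 8 (E)-6,7-dimethoxy-5-(methoxymethoxy)-2,2-diphenyl-1,3-benzodioxole-4-carbaldehyde oxime
Product: 10 6,7-dimethoxy-5-(methoxymethoxy)-2,2-diphenyl-1,3-benzodioxole-4-carbonitrile oxide, via hydroximoyl chloride 9 (not isolated)
Conditions: aq. NaOCl, CH2Cl2, 0 °C; cold work-up, stored at −20 °C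
Reagents that add atoms: none
Why: Hypochlorite oxidation of an aldoxime: C-chlorination gives the hydroximoyl chloride and base removes HCl (1,3-elimination) to the nitrile oxide, which should be isolable because ring A has no CH left to chlorinate and both positions ortho to the CNO carbon are substituted, blocking furoxan formation.

Step 8
Reactants: 11 methyl 3,5-dihydroxy-4-methoxybenzoate
Product: 12 methyl 3,5-bis(benzyloxy)-4-methoxybenzoate
Conditions: BnBr, K2CO3, DMF, 60 °C
Reagents that add atoms: benzyl bromide BrCc1ccccc1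
Why: Williamson ether synthesis on both phenols protects O3' and O5' as ethers that survive hydride, organolithium, peroxide and acid and fall in the final hydrogenolysis.

Step 9
Reactants: 12 methyl 3,5-bis(benzyloxy)-4-methoxybenzoate
Product: 13 [3,5-bis(benzyloxy)-4-methoxyphenyl]methanol
Conditions: LiAlH4, THF, 0 °C; aq. NaOH work-up
Reagents that add atoms: none
Why: Hydride reduction of the ester to the primary benzylic alcohol; benzyl and methyl ethers are inert.

Step 10
Reactants: 13 [3,5-bis(benzyloxy)-4-methoxyphenyl]methanol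
Product: 14 3,5-bis(benzyloxy)-4-methoxybenzaldehyde
Conditions: MnO2, CH2Cl2, rt
Reagents that add atoms: none
Why: Heterogeneous oxidation of a benzylic alcohol with MnO2 stops cleanly at the aldehyde.

Step 11
Reactants: 14 3,5-bis(benzyloxy)-4-methoxybenzaldehyde
Product: 15 1,3-bis(benzyloxy)-5-ethynyl-2-methoxybenzene
Conditions: dimethyl (1-diazo-2-oxopropyl)phosphonate, K2CO3, MeOH, rt
Reagents that add atoms: dimethyl (1-diazo-2-oxopropyl)phosphonate COP(=O)(OC)C(=[N+]=[N-])C(C)=O
Why: Ohira–Bestmann (Seyferth–Gilbert) homologation: methanolysis of the reagent releases the diazomethylphosphonate anion, which olefinates the aldehyde, and loss of N2 with a 1,2-hydrogen shift gives the terminal alkyne under mild carbonate conditions.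

Step 12
Reactants: 15 1,3-bis(benzyloxy)-5-ethynyl-2-methoxybenzene, 16 2-isopropoxy-4,4,5,5-tetramethyl-1,3,2-dioxaborolane
Product: 19 2-{[3,5-bis(benzyloxy)-4-methoxyphenyl]ethynyl}-4,4,5,5-tetramethyl-1,3,2-dioxaborolane, via lithium acetylide 17 (not isolated), via lithium alkynylborate 18 (not isolated)
Conditions: n-BuLi, THF, −78 °C; then 16, −78 °C; then HCl·Et2O, −78 °C → rt; filtered under Ar
Reagents that add atoms: none
Why: Deprotonation of the terminal alkyne, addition of the acetylide to the borate ester to form an ate complex, and removal of isopropoxide with anhydrous HCl is the standard route to alkynyl pinacol boronates; no water is admitted, so the labile C(sp)–B bond survives.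

Step 13
Reactants: 10 6,7-dimethoxy-5-(methoxymethoxy)-2,2-diphenyl-1,3-benzodioxole-4-carbonitrile oxide, 19 2-{[3,5-bis(benzyloxy)-4-methoxyphenyl]ethynyl}-4,4,5,5-tetramethyl-1,3,2-dioxaborolane
Product: 20 5-[3,5-bis(benzyloxy)-4-methoxyphenyl]-3-[6,7-dimethoxy-5-(methoxymethoxy)-2,2-diphenyl-1,3-benzodioxol-4-yl]-4-(4,4,5,5-tetramethyl-1,3,2-dioxaborolan-2-yl)isoxazole
Conditions: PhMe, 4 Å MS, 60–70 °C, Ar (19 in 1.3-fold excess)
Reagents that add atoms: none
Why: The nitrile oxide and the alkyne combine in a concerted, asynchronous Huisgen (3+2) cycloaddition in which the dipole carbon bonds to the boron-bearing alkyne carbon (the future C4–C3 bond) and the dipole oxygen to the aryl-bearing carbon (the temporary O–C2 link, cut again in step 16). The closest known reaction type is the thermal addition of hindered aryl nitrile oxides to internal alkynyl pinacol boronates, which gives isoxazole-4-boronates. The isoxazole ring closes intermolecularly, both of its new bonds forming in the one pericyclic event, so no exo/endo ring-closure question arises. No stereocentre is formed. The step needs regiocontrol (boron on isoxazole C4) and suppression of dipole dimerisation: the vacant p orbital on boron and the aryl group on the other alkyne carbon both steer the nucleophilic dipole oxygen to the aryl-bearing carbon, and the OMOM and ketal oxygens on the two ring A positions flanking the CNO carbon block furoxan formation, so the dipole can be warmed with the alkyne for as long as the crowded addition needs.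

Step 14
Reactants: 20 5-[3,5-bis(benzyloxy)-4-methoxyphenyl]-3-[6,7-dimethoxy-5-(methoxymethoxy)-2,2-diphenyl-1,3-benzodioxol-4-yl]-4-(4,4,5,5-tetramethyl-1,3,2-dioxaborolan-2-yl)isoxazole
Product: 21 5-[3,5-bis(benzyloxy)-4-methoxyphenyl]-3-[6,7-dimethoxy-5-(methoxymethoxy)-2,2-diphenyl-1,3-benzodioxol-4-yl]isoxazol-4-ol
Conditions: 30% H2O2, aq. NaOH, THF, 0 °C
Reagents that add atoms: hydrogen peroxide OO
Why: Oxidation of a C–B bond with basic hydrogen peroxide (hydroperoxide adds to boron, the isoxazolyl carbon migrates to oxygen, the borate ester hydrolyses) places oxygen exactly on the future C3; a 3,5-disubstituted isoxazole tolerates cold dilute base.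

Step 15
Reactants: 21 5-[3,5-bis(benzyloxy)-4-methoxyphenyl]-3-[6,7-dimethoxy-5-(methoxymethoxy)-2,2-diphenyl-1,3-benzodioxol-4-yl]isoxazol-4-ol
Product: 22 5-[3,5-bis(benzyloxy)-4-methoxyphenyl]-3-[6,7-dimethoxy-5-(methoxymethoxy)-2,2-diphenyl-1,3-benzodioxol-4-yl]-4-methoxyisoxazole
Conditions: MeI, K2CO3, acetone, 40 °C
Reagents that add atoms: iodomethane CI
Why: Williamson O-methylation of the phenol-like isoxazol-4-ol, which is substituted at C3 and C5 and so has no CH-keto tautomer to divert alkylation to carbon.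

Step 16
Reactants: 22 5-[3,5-bis(benzyloxy)-4-methoxyphenyl]-3-[6,7-dimethoxy-5-(methoxymethoxy)-2,2-diphenyl-1,3-benzodioxol-4-yl]-4-methoxyisoxazole
Product: 23 (2E)-3-amino-1-[3,5-bis(benzyloxy)-4-methoxyphenyl]-3-[6,7-dimethoxy-5-(methoxymethoxy)-2,2-diphenyl-1,3-benzodioxol-4-yl]-2-methoxyprop-2-en-1-one
Conditions: Mo(CO)6 (0.6 equiv), MeCN/H2O, reflux
Reagents that add atoms: none
Why: Reductive cleavage of the isoxazole N–O bond by zerovalent molybdenum with water as the proton source unmasks the β-enaminone (NH2 hydrogen-bonded to the carbonyl), while the benzyl ethers, ketal and MOM ether, which hydrogenation would endanger, stay in place.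

Step 17
Reactants: 23 (2E)-3-amino-1-[3,5-bis(benzyloxy)-4-methoxyphenyl]-3-[6,7-dimethoxy-5-(methoxymethoxy)-2,2-diphenyl-1,3-benzodioxol-4-yl]-2-methoxyprop-2-en-1-one
Product: 26 7-[3,5-bis(benzyloxy)-4-methoxyphenyl]-4,5,8-trimethoxy-2,2-diphenyl-9H-[1,3]dioxolo[4,5-f]chromen-9-one, via phenol enaminone 24 (not isolated), via hydroxyaryl diketone 25 (not isolated)
Conditions: 2 M aq. HCl, MeOH/THF, 50 °C
Reagents that add atoms: water O
Why: Acid cascade of known steps: the MOM acetal is cleaved, the vinylogous amide is hydrolysed to the 2-methoxy-1,3-diketone, and the freed phenol (O1) adds to the ring B ketone and loses water (the usual cyclodehydration of o-hydroxyaryl 1,3-diketones to flavones), while O5 stays locked in the ketal, which needs much harsher acid, so only O1 can close.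

Step 18
Reactants: 26 7-[3,5-bis(benzyloxy)-4-methoxyphenyl]-4,5,8-trimethoxy-2,2-diphenyl-9H-[1,3]dioxolo[4,5-f]chromen-9-one
Product: 27 2-(3,5-dihydroxy-4-methoxyphenyl)-5,6-dihydroxy-3,7,8-trimethoxy-4H-chromen-4-one
Conditions: H2 (1 atm), 10% Pd/C, THF/MeOH, rt
Reagents that add atoms: none
Why: Palladium-catalysed hydrogenolysis cleaves the two benzyl ethers and both benzylic C–O bonds of the diphenylmethylene ketal in one operation, and the tetrasubstituted C2=C3 bond of the flavone should not be reduced under these conditions.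

Compound list
1 | 2,3-dimethoxy-1,4-benzoquinone | COC1=C(OC)C(=O)C=CC1=O | starting material
2 | 5,6-dimethoxybenzene-1,2,4-triyl triacetate | CC(=O)Oc1cc(OC(C)=O)c(OC(C)=O)c(OC)c1OC | intermediate
3 | 5,6-dimethoxybenzene-1,2,4-triol | COc1c(O)cc(O)c(O)c1OC | intermediate
4 | dichlorodiphenylmethane | ClC(Cl)(c1ccccc1)c1ccccc1 | starting material
5 | 6,7-dimethoxy-2,2-diphenyl-1,3-benzodioxol-5-ol (free CH at C4, between the OH carbon and the dioxole) | COc1c(O)cc2OC(c3ccccc3)(c3ccccc3)Oc2c1OC | intermediate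
6 | 5-hydroxy-6,7-dimethoxy-2,2-diphenyl-1,3-benzodioxole-4-carbaldehyde | COc1c(O)c(C=O)c2OC(c3ccccc3)(c3ccccc3)Oc2c1OC | intermediate
7 | 6,7-dimethoxy-5-(methoxymethoxy)-2,2-diphenyl-1,3-benzodioxole-4-carbaldehyde | COCOc1c(C=O)c2OC(c3ccccc3)(c3ccccc3)Oc2c(OC)c1OC | intermediate
8 | (E)-6,7-dimethoxy-5-(methoxymethoxy)-2,2-diphenyl-1,3-benzodioxole-4-carbaldehyde oxime | COCOc1c(/C=N/O)c2OC(c3ccccc3)(c3ccccc3)Oc2c(OC)c1OC | intermediate
9 | (Z)-N-hydroxy-6,7-dimethoxy-5-(methoxymethoxy)-2,2-diphenyl-1,3-benzodioxole-4-carboximidoyl chloride (formed in the flask) | COCOc1c(/C(Cl)=N/O)c2OC(c3ccccc3)(c3ccccc3)Oc2c(OC)c1OC | intermediate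
10 | 6,7-dimethoxy-5-(methoxymethoxy)-2,2-diphenyl-1,3-benzodioxole-4-carbonitrile oxide (ring A dipole) | COCOc1c(C#[N+][O-])c2OC(c3ccccc3)(c3ccccc3)Oc2c(OC)c1OC | intermediate
11 | methyl 3,5-dihydroxy-4-methoxybenzoate | COC(=O)c1cc(O)c(OC)c(O)c1 | starting material
12 | methyl 3,5-bis(benzyloxy)-4-methoxybenzoate | COC(=O)c1cc(OCc2ccccc2)c(OC)c(OCc2ccccc2)c1 | intermediate
13 | [3,5-bis(benzyloxy)-4-methoxyphenyl]methanol | OCc1cc(OCc2ccccc2)c(OC)c(OCc2ccccc2)c1 | intermediate
14 | 3,5-bis(benzyloxy)-4-methoxybenzaldehyde | O=Cc1cc(OCc2ccccc2)c(OC)c(OCc2ccccc2)c1 | intermediate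
15 | 1,3-bis(benzyloxy)-5-ethynyl-2-methoxybenzene | C#Cc1cc(OCc2ccccc2)c(OC)c(OCc2ccccc2)c1 | intermediate
16 | 2-isopropoxy-4,4,5,5-tetramethyl-1,3,2-dioxaborolane | CC(C)OB1OC(C)(C)C(C)(C)O1 | starting material
17 | {[3,5-bis(benzyloxy)-4-methoxyphenyl]ethynyl}lithium (formed in the flask) | [Li]C#Cc1cc(OCc2ccccc2)c(OC)c(OCc2ccccc2)c1 | intermediate
18 | lithium 2-{[3,5-bis(benzyloxy)-4-methoxyphenyl]ethynyl}-2-isopropoxy-4,4,5,5-tetramethyl-1,3,2-dioxaborolan-2-uide (formed in the flask) | [Li+].CC(C)O[B-]1(C#Cc2cc(OCc3ccccc3)c(OC)c(OCc3ccccc3)c2)OC(C)(C)C(C)(C)O1 | intermediate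
19 | 2-{[3,5-bis(benzyloxy)-4-methoxyphenyl]ethynyl}-4,4,5,5-tetramethyl-1,3,2-dioxaborolane (ring B alkynylboronate) | CC1(C)OB(C#Cc2cc(OCc3ccccc3)c(OC)c(OCc3ccccc3)c2)OC1(C)C | intermediate
20 | 5-[3,5-bis(benzyloxy)-4-methoxyphenyl]-3-[6,7-dimethoxy-5-(methoxymethoxy)-2,2-diphenyl-1,3-benzodioxol-4-yl]-4-(4,4,5,5-tetramethyl-1,3,2-dioxaborolan-2-yl)isoxazole | COc1c(OCc2ccccc2)cc(-c2onc(-c3c(OCOC)c(OC)c(OC)c4OC(c5ccccc5)(c5ccccc5)Oc34)c2B2OC(C)(C)C(C)(C)O2)cc1OCc1ccccc1 | intermediate
21 | 5-[3,5-bis(benzyloxy)-4-methoxyphenyl]-3-[6,7-dimethoxy-5-(methoxymethoxy)-2,2-diphenyl-1,3-benzodioxol-4-yl]isoxazol-4-ol | COc1c(OCc2ccccc2)cc(-c2onc(-c3c(OCOC)c(OC)c(OC)c4OC(c5ccccc5)(c5ccccc5)Oc34)c2O)cc1OCc1ccccc1 | intermediate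
22 | 5-[3,5-bis(benzyloxy)-4-methoxyphenyl]-3-[6,7-dimethoxy-5-(methoxymethoxy)-2,2-diphenyl-1,3-benzodioxol-4-yl]-4-methoxyisoxazole | COc1c(OCc2ccccc2)cc(-c2onc(-c3c(OCOC)c(OC)c(OC)c4OC(c5ccccc5)(c5ccccc5)Oc34)c2OC)cc1OCc1ccccc1 | intermediate
23 | (2E)-3-amino-1-[3,5-bis(benzyloxy)-4-methoxyphenyl]-3-[6,7-dimethoxy-5-(methoxymethoxy)-2,2-diphenyl-1,3-benzodioxol-4-yl]-2-methoxyprop-2-en-1-one (NH2 cis to C=O) | N/C(c1c(OCOC)c(OC)c(OC)c2OC(c3ccccc3)(c3ccccc3)Oc12)=C(/OC)C(=O)c1cc(OCc2ccccc2)c(OC)c(OCc2ccccc2)c1 | intermediate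
24 | (2E)-3-amino-1-[3,5-bis(benzyloxy)-4-methoxyphenyl]-3-(5-hydroxy-6,7-dimethoxy-2,2-diphenyl-1,3-benzodioxol-4-yl)-2-methoxyprop-2-en-1-one (formed in the flask) | N/C(c1c(O)c(OC)c(OC)c2OC(c3ccccc3)(c3ccccc3)Oc12)=C(/OC)C(=O)c1cc(OCc2ccccc2)c(OC)c(OCc2ccccc2)c1 | intermediate
25 | 1-[3,5-bis(benzyloxy)-4-methoxyphenyl]-3-(5-hydroxy-6,7-dimethoxy-2,2-diphenyl-1,3-benzodioxol-4-yl)-2-methoxypropane-1,3-dione (racemic, formed in the flask) | COC(C(=O)c1c(O)c(OC)c(OC)c2OC(c3ccccc3)(c3ccccc3)Oc12)C(=O)c1cc(OCc2ccccc2)c(OC)c(OCc2ccccc2)c1 | intermediate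
26 | 7-[3,5-bis(benzyloxy)-4-methoxyphenyl]-4,5,8-trimethoxy-2,2-diphenyl-9H-[1,3]dioxolo[4,5-f]chromen-9-one (the 3,7,8-trimethoxyflavone with O5/O6 in the diphenylmethylene ketal and O3'/O5' benzylated) | COc1c(OCc2ccccc2)cc(-c2oc3c(OC)c(OC)c4OC(c5ccccc5)(c5ccccc5)Oc4c3c(=O)c2OC)cc1OCc1ccccc1 | intermediate
27 | 2-(3,5-dihydroxy-4-methoxyphenyl)-5,6-dihydroxy-3,7,8-trimethoxy-4H-chromen-4-one (5,6,3',5'-tetrahydroxy-3,7,8,4'-tetramethoxyflavone) | COc1c(O)cc(-c2oc3c(OC)c(OC)c(O)c(O)c3c(=O)c2OC)cc1O | target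

Total step count: 18. Longest linear sequence: 13 steps (steps 1–7, then 13–18); the ring B branch (steps 8–12) joins at step 13.

Steps most likely to fail

1. Step 13. The dipole may add with the reverse orientation or too slowly at its crowded carbon, while the alkynylboronate is lost to protodeboronation by traces of water. The fallback sets out from 10 and 15 and comes back at 26; it drops the boron handle and oxygenates C3 late. Nitrile oxide 10 is heated with terminal alkyne 15 in toluene, where the dipole oxygen should end on the substituted alkyne carbon, to give 5-[3,5-bis(benzyloxy)-4-methoxyphenyl]-3-[6,7-dimethoxy-5-(methoxymethoxy)-2,2-diphenyl-1,3-benzodioxol-4-yl]isoxazole F1. Mo(CO)6 in wet MeCN should open it to the enaminone F2. Aqueous HCl in MeOH/THF then runs the cascade of step 17 through the MOM-free enaminone F3 and the hydroxyaryl 1,3-diketone F4 to the 3-unsubstituted flavone F5. Dimethyldioxirane in acetone/CH2Cl2 at 0 °C epoxidises C2=C3 to the racemic epoxide F6, which catalytic TsOH isomerises to the flavonol F7. MeI/K2CO3 in acetone then gives 26.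

2. Step 17. The ketal may be hydrolysed before ring closure, which would let O5 compete with O1 for the ring B ketone, or the sequence may stall before dehydration and call for stronger acid that worsens the first problem. The fallback sets out from 23 and comes back at 27; it exchanges the acid-labile ketal for acid-stable benzyl ethers before any acid is used. Enaminone 23 is hydrogenolysed (H2, Pd/C, THF/MeOH), which should strip both benzyl ethers and the ketal but leave the MOM ether and the vinylogous amide, to give the tetrahydroxy enaminone F8. BnBr/K2CO3 in DMF re-protects the four phenols as the tetrabenzyl enaminone F9. Aqueous HCl in MeOH/THF takes it through the MOM-free tetrabenzyl enaminone F10 and the tetrabenzyl diketone F11 to the tetrabenzyl flavone F12. H2 over Pd/C then gives 27.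

3. Step 4. The only open ring position is hemmed in by the phenol and the dioxole oxygen, so formylation may stall at the hydroxymethyl stage, couple two rings through a methylene bridge, or lose the electron-rich phenoxide to air oxidation. The fallback sets out from 5 and comes back at 7, replacing electrophilic formylation by directed ortho-metalation and making step 5 unnecessary. Phenol 5 is converted with MOMCl/K2CO3 into the MOM ether F13. n-BuLi in THF (−78 → −20 °C) removes the single ring proton, which lies between two directing oxygens, to give the aryllithium F14. DMF adds to give the lithium hemiaminolate F15, and aqueous NH4Cl releases aldehyde 7.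

Further compounds
F1 | step 13 | 5-[3,5-bis(benzyloxy)-4-methoxyphenyl]-3-[6,7-dimethoxy-5-(methoxymethoxy)-2,2-diphenyl-1,3-benzodioxol-4-yl]isoxazole | COc1c(OCc2ccccc2)cc(-c2cc(-c3c(OCOC)c(OC)c(OC)c4OC(c5ccccc5)(c5ccccc5)Oc34)no2)cc1OCc1ccccc1
F2 | step 13 | (2Z)-3-amino-1-[3,5-bis(benzyloxy)-4-methoxyphenyl]-3-[6,7-dimethoxy-5-(methoxymethoxy)-2,2-diphenyl-1,3-benzodioxol-4-yl]prop-2-en-1-one | N/C(c1c(OCOC)c(OC)c(OC)c2OC(c3ccccc3)(c3ccccc3)Oc12)=C\C(=O)c1cc(OCc2ccccc2)c(OC)c(OCc2ccccc2)c1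
F3 | step 13 | (2Z)-3-amino-1-[3,5-bis(benzyloxy)-4-methoxyphenyl]-3-(5-hydroxy-6,7-dimethoxy-2,2-diphenyl-1,3-benzodioxol-4-yl)prop-2-en-1-one (formed in the flask) | N/C(c1c(O)c(OC)c(OC)c2OC(c3ccccc3)(c3ccccc3)Oc12)=C\C(=O)c1cc(OCc2ccccc2)c(OC)c(OCc2ccccc2)c1
F4 | step 13 | 1-[3,5-bis(benzyloxy)-4-methoxyphenyl]-3-(5-hydroxy-6,7-dimethoxy-2,2-diphenyl-1,3-benzodioxol-4-yl)propane-1,3-dione (formed in the flask) | O=C(CC(=O)c1cc(OCc2ccccc2)c(OC)c(OCc2ccccc2)c1)c1c(O)c(OC)c(OC)c2OC(c3ccccc3)(c3ccccc3)Oc12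
F5 | step 13 | 7-[3,5-bis(benzyloxy)-4-methoxyphenyl]-4,5-dimethoxy-2,2-diphenyl-9H-[1,3]dioxolo[4,5-f]chromen-9-one | COc1c(OCc2ccccc2)cc(-c2cc(=O)c3c4OC(c5ccccc5)(c5ccccc5)Oc4c(OC)c(OC)c3o2)cc1OCc1ccccc1
F6 | step 13 | racemic 2,3-epoxide of F5 (cis-fused oxirane across C2–C3 of the pyranone; one enantiomer drawn) | O=C1[C@H]2O[C@@]2(c2cc(OCc3ccccc3)c(OC)c(OCc3ccccc3)c2)Oc2c(OC)c(OC)c3OC(c4ccccc4)(c4ccccc4)Oc3c12
F7 | step 13 | 7-[3,5-bis(benzyloxy)-4-methoxyphenyl]-8-hydroxy-4,5-dimethoxy-2,2-diphenyl-9H-[1,3]dioxolo[4,5-f]chromen-9-one | COc1c(OCc2ccccc2)cc(-c2oc3c(OC)c(OC)c4OC(c5ccccc5)(c5ccccc5)Oc4c3c(=O)c2O)cc1OCc1ccccc1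
F8 | step 17 | (2E)-3-amino-3-[2,3-dihydroxy-4,5-dimethoxy-6-(methoxymethoxy)phenyl]-1-(3,5-dihydroxy-4-methoxyphenyl)-2-methoxyprop-2-en-1-one | N/C(c1c(OCOC)c(OC)c(OC)c(O)c1O)=C(/OC)C(=O)c1cc(O)c(OC)c(O)c1
F9 | step 17 | (2E)-3-amino-3-[2,3-bis(benzyloxy)-4,5-dimethoxy-6-(methoxymethoxy)phenyl]-1-[3,5-bis(benzyloxy)-4-methoxyphenyl]-2-methoxyprop-2-en-1-one | N/C(c1c(OCOC)c(OC)c(OC)c(OCc2ccccc2)c1OCc1ccccc1)=C(/OC)C(=O)c1cc(OCc2ccccc2)c(OC)c(OCc2ccccc2)c1
F10 | step 17 | (2E)-3-amino-3-[2,3-bis(benzyloxy)-6-hydroxy-4,5-dimethoxyphenyl]-1-[3,5-bis(benzyloxy)-4-methoxyphenyl]-2-methoxyprop-2-en-1-one (formed in the flask) | N/C(c1c(O)c(OC)c(OC)c(OCc2ccccc2)c1OCc1ccccc1)=C(/OC)C(=O)c1cc(OCc2ccccc2)c(OC)c(OCc2ccccc2)c1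
F11 | step 17 | 1-[2,3-bis(benzyloxy)-6-hydroxy-4,5-dimethoxyphenyl]-3-[3,5-bis(benzyloxy)-4-methoxyphenyl]-2-methoxypropane-1,3-dione (racemic, formed in the flask) | COC(C(=O)c1c(O)c(OC)c(OC)c(OCc2ccccc2)c1OCc1ccccc1)C(=O)c1cc(OCc2ccccc2)c(OC)c(OCc2ccccc2)c1
F12 | step 17 | 5,6-bis(benzyloxy)-2-[3,5-bis(benzyloxy)-4-methoxyphenyl]-3,7,8-trimethoxy-4H-chromen-4-one | COc1c(OCc2ccccc2)cc(-c2oc3c(OC)c(OC)c(OCc4ccccc4)c(OCc4ccccc4)c3c(=O)c2OC)cc1OCc1ccccc1
F13 | step 4 | 4,5-dimethoxy-6-(methoxymethoxy)-2,2-diphenyl-1,3-benzodioxole | COCOc1cc2OC(c3ccccc3)(c3ccccc3)Oc2c(OC)c1OC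
F14 | step 4 | [6,7-dimethoxy-5-(methoxymethoxy)-2,2-diphenyl-1,3-benzodioxol-4-yl]lithium (formed in the flask) | COCOc1c([Li])c2OC(c3ccccc3)(c3ccccc3)Oc2c(OC)c1OC
F15 | step 4 | lithium [6,7-dimethoxy-5-(methoxymethoxy)-2,2-diphenyl-1,3-benzodioxol-4-yl](dimethylamino)methanolate (racemic, formed in the flask) | [Li+].COCOc1c(C([O-])N(C)C)c2OC(c3ccccc3)(c3ccccc3)Oc2c(OC)c1OC
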